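**Assumption:** Serpyllin has no stereocentre and no configurationally fixed axis, so it is one achiral compound and the SMILES below need no stereo descriptors.

## Retrosynthetic overview

1. Ring B is bought as 2,3,4-trimethoxybenzoic acid 1 and turned, through its chloride 2, into the β-keto sulfoxonium ylide 3; ring A is bought complete as 2-hydroxy-3,4-dimethoxybenzaldehyde 4.
2. Key disconnection C4–C3 (with O1–C2): the formyl carbon of 4 acts as an acyl anion equivalent (acylrhodium) and the ylide carbon of 3 as an α-keto carbene (enolonium equivalent). Their union gives 1,3-diketone 5, which closes ring C to flavone 6 in the same flask.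
3. Last disconnection C5–O: ketone-directed C–H oxygenation of 6 through trifluoroacetate 7 gives Serpyllin 8.
4. Ring order: rings A and B are carried in intact; ring C (the pyranone) is the only ring formed, in step 2.

## Route

Step 1
Reactants: 1 2,3,4-trimethoxybenzoic acid
Product: 3 dimethylsulfoxonium 2-oxo-2-(2,3,4-trimethoxyphenyl)ethylide, via acid chloride 2 (not isolated)
Conditions: (COCl)2 (1.2 equiv), DMF (cat.), CH2Cl2, 0 °C to rt, evaporate; then add in THF to Me3S(O)I/KOtBu (3 equiv each, THF, reflux 2 h, cooled to 0 °C), 0 °C to rt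
Reagents that add atoms: trimethylsulfoxonium iodide C[S+](C)(C)=O.[I-] (gives the CH=S(O)Me2 unit); oxalyl chloride O=C(Cl)C(=O)Cl (its chlorine stays only in 2)
Why: Acylation of the Corey–Chaykovsky ylide (dimethylsulfoxonium methylide) by an acid chloride is a standard nucleophilic acyl substitution, and the excess ylide deprotonates the acylsulfoxonium salt to the stabilised β-keto sulfoxonium ylide, with no stereocentre arising.

Step 2
Reactants: 3 dimethylsulfoxonium 2-oxo-2-(2,3,4-trimethoxyphenyl)ethylide (1.2 equiv); 4 2-hydroxy-3,4-dimethoxybenzaldehyde (1.0 equiv)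
Product: 6 7,8-dimethoxy-2-(2,3,4-trimethoxyphenyl)-4H-chromen-4-one, via 1,3-diketone 5 (not isolated)
Conditions: [(C5Me5)RhCl2]2 (2.5 mol %), AgSbF6 (10 mol %), NaOAc (30 mol %), ClCH2CH2Cl, 80 °C, 12 h; then TsOH·H2O (20 mol %), 80 °C, 2 h
Reagents that add atoms: none
Why: This is a chelation-assisted aldehyde C–H acylmethylation with a sulfoxonium ylide as carbene precursor followed by cyclodehydration, in which phenoxide-directed rhodation of the formyl C–H makes the aldehyde carbon of 4 a nucleophilic acylrhodium (an acyl anion equivalent) that migrates onto the electrophilic α-oxo carbene carbon released from 3 with loss of DMSO (an enolonium-type centre), so that two formally electrophilic carbons are joined as C4–C3 of diketone 5, and TsOH then closes ring C by attack of the phenol on the distal ketone, with no stereocentre formed.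

Step 3
Reactants: 6 7,8-dimethoxy-2-(2,3,4-trimethoxyphenyl)-4H-chromen-4-one
Product: 8 Serpyllin (5-hydroxy-7,8-dimethoxy-2-(2,3,4-trimethoxyphenyl)-4H-chromen-4-one), via aryl trifluoroacetate 7 (not isolated)
Conditions: [RuCl2(p-cymene)]2 (5 mol %), PhI(OCOCF3)2 (2.0 equiv), CF3CO2H/(CF3CO)2O 3:1, 80 °C; then aq Na2S2O3/NaHCO3 work-up, rt
Reagents that add atoms: [bis(trifluoroacetoxy)iodo]benzene O=C(OI(OC(=O)C(F)(F)F)c1ccccc1)C(F)(F)F (gives the C5 oxygen, and the trifluoroacetyl group of 7)
Why: This is a ketone-directed ruthenium-catalysed C–H hydroxylation, in which the C4 carbonyl guides cycloruthenation to the only peri C–H (C5, para to the 8-methoxy group), oxidation by PhI(OCOCF3)2 and C–O reductive elimination give trifluoroacetate 7, and this ester is shielded from over-oxidation until the reductive quench and mild hydrolysis free the hydrogen-bonded 5-OH, with no stereocentre formed.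

## Compound list

1 | 2,3,4-trimethoxybenzoic acid | COc1ccc(C(=O)O)c(OC)c1OC | starting material
2 | 2,3,4-trimethoxybenzoyl chloride | COc1ccc(C(Cl)=O)c(OC)c1OC | intermediate
3 | dimethylsulfoxonium 2-oxo-2-(2,3,4-trimethoxyphenyl)ethylide | COc1ccc(C(=O)C=S(C)(C)=O)c(OC)c1OC | intermediate
4 | 2-hydroxy-3,4-dimethoxybenzaldehyde | COc1ccc(C=O)c(O)c1OC | starting material
5 | 1-(2-hydroxy-3,4-dimethoxyphenyl)-3-(2,3,4-trimethoxyphenyl)propane-1,3-dione | COc1ccc(C(=O)CC(=O)c2ccc(OC)c(OC)c2OC)c(O)c1OC | intermediate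
6 | 7,8-dimethoxy-2-(2,3,4-trimethoxyphenyl)-4H-chromen-4-one | COc1ccc(-c2cc(=O)c3ccc(OC)c(OC)c3o2)c(OC)c1OC | intermediate
7 | 7,8-dimethoxy-4-oxo-2-(2,3,4-trimethoxyphenyl)-4H-chromen-5-yl trifluoroacetate | COc1ccc(-c2cc(=O)c3c(OC(=O)C(F)(F)F)cc(OC)c(OC)c3o2)c(OC)c1OC | intermediate
8 | Serpyllin, 5-hydroxy-7,8-dimethoxy-2-(2,3,4-trimethoxyphenyl)-4H-chromen-4-one | COc1ccc(-c2cc(=O)c3c(O)cc(OC)c(OC)c3o2)c(OC)c1OC | target

## Step count and risks

Total step count: 3. Longest linear sequence: 3 (1 → 3 → 6 → 8); aldehyde 4 is bought.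

The steps most likely to fail, in order of concern:

(a) The key C4–C3 union of step 2. The carbene from 3 may insert into the phenol O–H of 4 instead of the acyl–rhodium bond, or 3 may direct rhodation of its own C6'–H and self-condense. The fallback sets out from acid chloride 2 (made from 1 as in step 1). It is used to esterify commercial 1-(2-hydroxy-3,4-dimethoxyphenyl)ethan-1-one F1 (pyridine, DMAP cat., CH2Cl2) to give 6-acetyl-2,3-dimethoxyphenyl 2,3,4-trimethoxybenzoate F2. KOH in pyridine at 50 °C (Baker–Venkataraman O-to-C acyl shift) then gives diketone 5, where the route is rejoined for the acid-catalysed ring closure to 6.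

(b) The C5–H oxygenation of step 3. The hypervalent iodine oxidant may attack the electron-rich trimethoxyphenyl ring, or oxidise the product (a para-methoxyphenol once the ester is cleaved) to the 5,8-quinone. The fallback sets out from ylide 3 and carries the C5 oxygen in from the start:
- Commercial 1,2,3,5-tetramethoxybenzene F3 is formylated (POCl3, DMF, Vilsmeier–Haack) to 2,3,4,6-tetramethoxybenzaldehyde F4.
- AlCl3 in CH2Cl2 removes the twisted, doubly flanked 2-O-methyl group to give 2-hydroxy-3,4,6-trimethoxybenzaldehyde F5. This regioselectivity is argued by analogy with the corresponding acetophenone.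
- The step 2 conditions couple F5 with 3 through 1-(2-hydroxy-3,4,6-trimethoxyphenyl)-3-(2,3,4-trimethoxyphenyl)propane-1,3-dione F6 to 5,7,8-trimethoxy-2-(2,3,4-trimethoxyphenyl)-4H-chromen-4-one F7.
- BCl3 (CH2Cl2, −78 to 0 °C) cleaves only the carbonyl-chelated 5-O-methyl group, coming back to the route at 8.

(c) The ylide formation of step 1. The hindered, electron-rich ortho-methoxy acid chloride may react slowly or be acylated twice. The fallback sets out from acid chloride 2 and changes the carbene precursor. Me3SiCHN2 (MeCN/THF, 0 °C to rt) gives 2-diazo-1-(2,3,4-trimethoxyphenyl)ethan-1-one F8. F8 replaces 3 in step 2 under the same [(C5Me5)RhCl2]2/AgSbF6 system, with N2 lost in place of DMSO, and the route is rejoined at diketone 5.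

## Further compounds

F1 | step 2 | 1-(2-hydroxy-3,4-dimethoxyphenyl)ethan-1-one | COc1ccc(C(C)=O)c(O)c1OC
F2 | step 2 | 6-acetyl-2,3-dimethoxyphenyl 2,3,4-trimethoxybenzoate | COc1ccc(C(C)=O)c(OC(=O)c2ccc(OC)c(OC)c2OC)c1OC
F3 | step 3 | 1,2,3,5-tetramethoxybenzene | COc1cc(OC)c(OC)c(OC)c1
F4 | step 3 | 2,3,4,6-tetramethoxybenzaldehyde | O=Cc1c(OC)cc(OC)c(OC)c1OC
F5 | step 3 | 2-hydroxy-3,4,6-trimethoxybenzaldehyde | O=Cc1c(OC)cc(OC)c(OC)c1O
F6 | step 3 | 1-(2-hydroxy-3,4,6-trimethoxyphenyl)-3-(2,3,4-trimethoxyphenyl)propane-1,3-dione | COc1cc(OC)c(C(=O)CC(=O)c2ccc(OC)c(OC)c2OC)c(O)c1OC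
F7 | step 3 | 5,7,8-trimethoxy-2-(2,3,4-trimethoxyphenyl)-4H-chromen-4-one | COc1ccc(-c2cc(=O)c3c(OC)cc(OC)c(OC)c3o2)c(OC)c1OC
F8 | step 1 | 2-diazo-1-(2,3,4-trimethoxyphenyl)ethan-1-one | COc1ccc(C(=O)C=[N+]=[N-])c(OC)c1OC
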